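**Assumption:** the single stereocentre is (R), as encoded by the [C@H] in the target SMILES. The exact ketoreductase variant for step 3 is not known in advance and would be picked from a commercial anti-Prelog KRED panel. The route is designed from general precedent and has not been run.

## Retrosynthetic overview

1. The benzofuran ring is formed last, by 5-endo-dig cyclisation of the o-alkynylphenol released from diaryl alkyne 25, which comes from Sonogashira coupling of iodoarene 24 with alkyne 17.
2. Iodoarene 24 comes from resorcinol bis-MOM ether by two directed ortho-lithiations: C2 geranylation, then C4 iodination.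
3. Alkyne 17 comes from an aryl triflate; its dihydrobenzofuran ring is formed first, by 5-exo phenoxide opening (inversion) of trisubstituted epoxide 12.
4. Epoxide 12 comes from diol 11, made by adding the aryllithium of phloroglucinol-derived 8 to terminal epoxide 5.
5. Epoxide 5 carries the only stereocentre, set by ketoreductase reduction of achiral α-chloroketone 3. Ring order: dihydrofuran (step 11), then furan (step 21).

## Route

**Step 1**
- Reactants: 1, 3-hydroxy-3-methylbutan-2-one
- Product: 2, 3-(methoxymethoxy)-3-methylbutan-2-one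
- Conditions: MOMCl, i-Pr2NEt, NaI (cat.), CH2Cl2, 0 °C → reflux
- Reagents that add atoms: chloromethyl methyl ether, COCCl
- Why: MOM acetalisation (O-alkylation) masks the tertiary OH so that later bases cannot cause epoxide migration (Payne rearrangement) or oxetanone formation.

**Step 2**
- Reactants: 2
- Product: 3, 1-chloro-3-(methoxymethoxy)-3-methylbutan-2-one
- Conditions: LDA, THF, −78 °C; TMSCl; then NCS, THF, 0 °C
- Reagents that add atoms: N-chlorosuccinimide, O=C1CCC(=O)N1Cl
- Why: α-chlorination via the silyl enol ether is regiospecific because only the methyl side of the ketone can enolise.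

**Step 3**
- Reactants: 3
- Product: 4, (2S)-1-chloro-3-(methoxymethoxy)-3-methylbutan-2-ol
- Conditions: anti-Prelog ketoreductase (Lactobacillus kefir ADH type), NADP+ (cat.), i-PrOH (10% v/v), KPi buffer pH 7, 30 °C
- Reagents that add atoms: none
- Why: biocatalytic asymmetric ketone reduction; the ketoreductase delivers NADPH hydride to one enantiotopic face of the achiral chloromethyl ketone (small CH2Cl versus bulky CMe2OMOM), setting the only stereocentre as (S).

**Step 4**
- Reactants: 4
- Product: 5, (2R)-2-[2-(methoxymethoxy)propan-2-yl]oxirane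
- Conditions: K2CO3, MeOH, 0 °C → rt
- Reagents that add atoms: none
- Why: intramolecular Williamson closure of the chlorohydrin; the stereocentre is untouched (the S→R label change is only a CIP priority change).

**Step 5**
- Reactants: 6, phloroglucinol (benzene-1,3,5-triol)
- Product: 7, 5-[(triisopropylsilyl)oxy]benzene-1,3-diol
- Conditions: 6 (3 equiv), TIPSCl (1 equiv), imidazole, DMF, 0 °C → rt
- Reagents that add atoms: triisopropylsilyl chloride, CC(C)[Si](Cl)(C(C)C)C(C)C
- Why: mono-silylation of the symmetric triol (excess triol suppresses bis-silylation) marks the oxygen that becomes the free 6-OH with a bulky, non-directing group.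

**Step 6**
- Reactants: 7
- Product: 8, [3,5-bis(methoxymethoxy)phenoxy]triisopropylsilane
- Conditions: MOMCl, i-Pr2NEt, CH2Cl2, 0 °C → rt
- Reagents that add atoms: chloromethyl methyl ether, COCCl
- Why: MOM protection gives two equivalent ortho-directing groups flanking the carbon that must carry the side chain.

**Step 7**
- Reactants: 8; 5
- Product: 9, (2R)-1-[2,6-bis(methoxymethoxy)-4-(triisopropylsilyloxy)phenyl]-3-(methoxymethoxy)-3-methylbutan-2-ol
- Conditions: n-BuLi, THF, 0 °C; then 5, BF3·OEt2, −78 °C
- Reagents that add atoms: none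
- Why: directed ortho-metalation between the two OMOM groups, then BF3-assisted SN2 opening of the terminal epoxide at CH2, which leaves the stereocentre untouched.

**Step 8**
- Reactants: 9
- Product: 10, 2-[(2R)-2,3-dihydroxy-3-methylbutyl]-5-(triisopropylsilyloxy)benzene-1,3-diol
- Conditions: HCl (0.5 M in MeOH), rt → 35 °C
- Reagents that add atoms: none
- Why: acidic acetal hydrolysis removes all three MOM groups while the aryl TIPS ether and the diol survive dilute methanolic acid.

**Step 9**
- Reactants: 10
- Product: 11, (2R)-1-[2,6-bis(benzyloxy)-4-(triisopropylsilyloxy)phenyl]-3-methylbutane-2,3-diol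
- Conditions: BnBr (2.1 equiv), K2CO3, acetone, reflux
- Reagents that add atoms: benzyl bromide, BrCc1ccccc1
- Why: Williamson O-benzylation of the two phenols only, giving phenol protection that can later be removed without acid in the presence of an epoxide.

**Step 10**
- Reactants: 11
- Product: 12, (3,5-bis(benzyloxy)-4-{[(2S)-3,3-dimethyloxiran-2-yl]methyl}phenoxy)triisopropylsilane
- Conditions: MsCl, Et3N, CH2Cl2, −10 °C; then K2CO3, MeOH, rt
- Reagents that add atoms: none (the mesylate is expelled)
- Why: selective mesylation of the secondary OH, then 3-exo-tet displacement by the tertiary alkoxide with clean inversion, gives the (S)-epoxide while the phenols are still blocked.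

**Step 11**
- Reactants: 12
- Product: 13, (2R)-2-(2-hydroxypropan-2-yl)-6-(triisopropylsilyloxy)-2,3-dihydro-1-benzofuran-4-ol
- Conditions: H2 (1 atm), 10% Pd/C, K2CO3, MeOH/EtOAc, rt
- Reagents that add atoms: none
- Why: benzyl hydrogenolysis, then base-mediated 5-exo-tet epoxide opening by phenoxide with inversion, fixes the final (R) centre; the two ortho phenols are equivalent, so either gives the same product.

**Step 12**
- Reactants: 13
- Product: 14, (2R)-2-(2-hydroxypropan-2-yl)-6-(triisopropylsilyloxy)-2,3-dihydro-1-benzofuran-4-yl trifluoromethanesulfonate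
- Conditions: PhNTf2, Et3N, DMAP (cat.), CH2Cl2, rt
- Reagents that add atoms: N-phenylbis(trifluoromethanesulfonimide), O=S(=O)(N(c1ccccc1)S(=O)(=O)C(F)(F)F)C(F)(F)F
- Why: phenol-selective triflation; the mild reagent leaves the tertiary alcohol alone.

**Step 13**
- Reactants: 14; 15, ethynyltrimethylsilane
- Product: 16, 2-[(2R)-6-(triisopropylsilyloxy)-4-[(trimethylsilyl)ethynyl]-2,3-dihydro-1-benzofuran-2-yl]propan-2-ol
- Conditions: Pd(PPh3)2Cl2, CuI, Et3N, DMF, 70 °C
- Reagents that add atoms: none
- Why: Sonogashira coupling of the aryl triflate, which has only meta oxygen donors and is therefore reactive enough.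

**Step 14**
- Reactants: 16
- Product: 17, (2R)-4-ethynyl-2-(2-hydroxypropan-2-yl)-2,3-dihydro-1-benzofuran-6-ol
- Conditions: TBAF, THF, 0 °C → rt
- Reagents that add atoms: none
- Why: fluoride desilylation cleaves the C–SiMe3 and aryl O–TIPS bonds in one operation; nothing else is fluoride-sensitive.

**Step 15**
- Reactants: 18, resorcinol
- Product: 19, 1,3-bis(methoxymethoxy)benzene
- Conditions: MOMCl, i-Pr2NEt, CH2Cl2, 0 °C → rt
- Reagents that add atoms: chloromethyl methyl ether, COCCl
- Why: MOM protection installs the two directing groups for ortho-metalation.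

**Step 16**
- Reactants: 19; 20, geranyl bromide, (2E)-1-bromo-3,7-dimethylocta-2,6-diene
- Product: 21, 2-[(2E)-3,7-dimethylocta-2,6-dien-1-yl]-1,3-bis(methoxymethoxy)benzene
- Conditions: n-BuLi, THF, 0 °C → rt; then 20, −78 °C → rt
- Reagents that add atoms: none
- Why: directed ortho-metalation at the doubly activated C2, then SN2 alkylation with the primary allylic bromide, which keeps the (E)-alkene.

**Step 17**
- Reactants: 21
- Product: 22, 3-[(2E)-3,7-dimethylocta-2,6-dien-1-yl]-1-iodo-2,4-bis(methoxymethoxy)benzene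
- Conditions: n-BuLi, TMEDA, THF, −20 → 0 °C; then I2, −78 °C
- Reagents that add atoms: iodine, II
- Why: a second directed ortho-metalation (ortho to OMOM) with iodine quench places iodine at C4 without electrophilic iodination, which would attack the geranyl alkenes.

**Step 18**
- Reactants: 22
- Product: 23, 2-[(2E)-3,7-dimethylocta-2,6-dien-1-yl]-4-iodobenzene-1,3-diol
- Conditions: HCl (0.5 M in MeOH), rt
- Reagents that add atoms: none
- Why: MOM acetal hydrolysis is much faster than protonation of the trisubstituted alkenes under dilute acid at room temperature.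

**Step 19**
- Reactants: 23
- Product: 24, 2-[(2E)-3,7-dimethylocta-2,6-dien-1-yl]-4-iodo-1,3-phenylene diacetate
- Conditions: Ac2O, pyridine, DMAP (cat.), CH2Cl2, 0 °C → rt
- Reagents that add atoms: acetic anhydride, CC(=O)OC(C)=O
- Why: acetylation turns the air-sensitive, electron-rich iodoresorcinol into a stable o-iodoaryl acetate, a better oxidative-addition partner.

**Step 20**
- Reactants: 24; 17
- Product: 25, 2-[(2E)-3,7-dimethylocta-2,6-dien-1-yl]-4-{[(2R)-6-hydroxy-2-(2-hydroxypropan-2-yl)-2,3-dihydro-1-benzofuran-4-yl]ethynyl}-1,3-phenylene diacetate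
- Conditions: Pd(PPh3)2Cl2 (3 mol%), CuI (5 mol%), Et3N/THF, rt, Ar
- Reagents that add atoms: none
- Why: Sonogashira coupling of the aryl iodide at room temperature tolerates the free phenol, tertiary alcohol, acetates and geranyl chain.

**Step 21**
- Reactants: 25
- Product: 26, mulberrofuran X
- Conditions: Cs2CO3, MeOH/DMF (1:4), degassed, 60 °C; aq. NH4Cl work-up
- Reagents that add atoms: none
- Why: methanolysis of both acetates, then base-promoted 5-endo-dig hydroalkoxylation by the only phenoxide ortho to the alkyne, closes the 2-arylbenzofuran without acid, so the geranyl phenol and stereocentre are untouched.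

## Compound list

1 | 3-hydroxy-3-methylbutan-2-one | CC(=O)C(C)(C)O | starting material
2 | 3-(methoxymethoxy)-3-methylbutan-2-one | CC(=O)C(C)(C)OCOC | intermediate
3 | 1-chloro-3-(methoxymethoxy)-3-methylbutan-2-one | ClCC(=O)C(C)(C)OCOC | intermediate
4 | (2S)-1-chloro-3-(methoxymethoxy)-3-methylbutan-2-ol | ClC[C@@H](O)C(C)(C)OCOC | intermediate
5 | (2R)-2-[2-(methoxymethoxy)propan-2-yl]oxirane | C1[C@@H](O1)C(C)(C)OCOC | intermediate
6 | phloroglucinol | Oc1cc(O)cc(O)c1 | starting material
7 | 5-[(triisopropylsilyl)oxy]benzene-1,3-diol | Oc1cc(O)cc(O[Si](C(C)C)(C(C)C)C(C)C)c1 | intermediate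
8 | [3,5-bis(methoxymethoxy)phenoxy]triisopropylsilane | COCOc1cc(OCOC)cc(O[Si](C(C)C)(C(C)C)C(C)C)c1 | intermediate
9 | (2R)-1-[2,6-bis(methoxymethoxy)-4-(triisopropylsilyloxy)phenyl]-3-(methoxymethoxy)-3-methylbutan-2-ol | COCOc1cc(O[Si](C(C)C)(C(C)C)C(C)C)cc(OCOC)c1C[C@@H](O)C(C)(C)OCOC | intermediate
10 | 2-[(2R)-2,3-dihydroxy-3-methylbutyl]-5-(triisopropylsilyloxy)benzene-1,3-diol | Oc1cc(O[Si](C(C)C)(C(C)C)C(C)C)cc(O)c1C[C@@H](O)C(C)(C)O | intermediate
11 | (2R)-1-[2,6-bis(benzyloxy)-4-(triisopropylsilyloxy)phenyl]-3-methylbutane-2,3-diol | c1ccccc1COc1cc(O[Si](C(C)C)(C(C)C)C(C)C)cc(OCc2ccccc2)c1C[C@@H](O)C(C)(C)O | intermediate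
12 | (3,5-bis(benzyloxy)-4-{[(2S)-3,3-dimethyloxiran-2-yl]methyl}phenoxy)triisopropylsilane | CC(C)[Si](Oc1cc(OCc2ccccc2)c(C[C@@H]2OC2(C)C)c(OCc2ccccc2)c1)(C(C)C)C(C)C | intermediate
13 | (2R)-2-(2-hydroxypropan-2-yl)-6-(triisopropylsilyloxy)-2,3-dihydro-1-benzofuran-4-ol | Oc1cc(O[Si](C(C)C)(C(C)C)C(C)C)cc2c1C[C@H](C(C)(C)O)O2 | intermediate
14 | (2R)-2-(2-hydroxypropan-2-yl)-6-(triisopropylsilyloxy)-2,3-dihydro-1-benzofuran-4-yl trifluoromethanesulfonate | O=S(=O)(Oc1cc(O[Si](C(C)C)(C(C)C)C(C)C)cc2c1C[C@H](C(C)(C)O)O2)C(F)(F)F | intermediate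
15 | ethynyltrimethylsilane | C#C[Si](C)(C)C | starting material
16 | 2-[(2R)-6-(triisopropylsilyloxy)-4-[(trimethylsilyl)ethynyl]-2,3-dihydro-1-benzofuran-2-yl]propan-2-ol | C[Si](C)(C)C#Cc1cc(O[Si](C(C)C)(C(C)C)C(C)C)cc2c1C[C@H](C(C)(C)O)O2 | intermediate
17 | (2R)-4-ethynyl-2-(2-hydroxypropan-2-yl)-2,3-dihydro-1-benzofuran-6-ol | C#Cc1cc(O)cc2c1C[C@H](C(C)(C)O)O2 | intermediate
18 | resorcinol | Oc1cccc(O)c1 | starting material
19 | 1,3-bis(methoxymethoxy)benzene | COCOc1cccc(OCOC)c1 | intermediate
20 | geranyl bromide, (2E)-1-bromo-3,7-dimethylocta-2,6-diene | CC(C)=CCC/C(C)=C/CBr | starting material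
21 | 2-[(2E)-3,7-dimethylocta-2,6-dien-1-yl]-1,3-bis(methoxymethoxy)benzene | CC(C)=CCC/C(C)=C/Cc1c(OCOC)cccc1OCOC | intermediate
22 | 3-[(2E)-3,7-dimethylocta-2,6-dien-1-yl]-1-iodo-2,4-bis(methoxymethoxy)benzene | CC(C)=CCC/C(C)=C/Cc1c(OCOC)ccc(I)c1OCOC | intermediate
23 | 2-[(2E)-3,7-dimethylocta-2,6-dien-1-yl]-4-iodobenzene-1,3-diol | CC(C)=CCC/C(C)=C/Cc1c(O)ccc(I)c1O | intermediate
24 | 2-[(2E)-3,7-dimethylocta-2,6-dien-1-yl]-4-iodo-1,3-phenylene diacetate | CC(C)=CCC/C(C)=C/Cc1c(OC(C)=O)ccc(I)c1OC(C)=O | intermediate
25 | 2-[(2E)-3,7-dimethylocta-2,6-dien-1-yl]-4-{[(2R)-6-hydroxy-2-(2-hydroxypropan-2-yl)-2,3-dihydro-1-benzofuran-4-yl]ethynyl}-1,3-phenylene diacetate | CC(C)=CCC/C(C)=C/Cc1c(OC(C)=O)ccc(C#Cc2cc(O)cc3c2C[C@H](C(C)(C)O)O3)c1OC(C)=O | intermediate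
26 | mulberrofuran X | CC(C)=CCC/C(C)=C/Cc1c(O)ccc2cc(-c3cc(O)cc4c3C[C@H](C(C)(C)O)O4)oc12 | target

## Summary

**Total steps:** 21

**Longest linear sequence:** 14 (steps 1–4, 7–14, 20, 21)

**Three steps most likely to fail, with fallbacks:**

- **Step 17 (second lithiation/iodination next to the geranyl chain).** Deprotonation at the benzylic/allylic CH2 could compete with ring lithiation. Fallback: install the halogen first. Take 4-bromoresorcinol bis-MOM ether, deprotonate the C2–H between the two OMOM groups with LiTMP, geranylate, then convert Br to I by Br/Li exchange and I2 quench, rejoining at 22.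
- **Step 7 (hindered aryllithium plus epoxide 5 with BF3).** Lewis-acid rearrangement of the epoxide or sluggish addition is possible. Fallback: change the organometallic and mechanism. Quench lithiated 8 with I2, do I/Mg exchange on the aryl iodide (i-PrMgCl·LiCl), and open 5 by a CuI-catalysed Grignard addition with no Lewis acid.
- **Step 3 (ketoreductase activity and ee on the hindered chloroketone).** No panel enzyme may give both adequate rate and high ee. Fallback: reduce 3 with NaBH4, close to racemic 5, and obtain (R)-5 by Co-salen hydrolytic kinetic resolution of the terminal epoxide.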